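**Strategy.** The oxolane ring (O1, C2–C5; 2,3-trans-3,4-cis-4,5-trans) is a meso unit carrying two identical (1R,2S) aryl ether arms, so one arm-bearing aryl bromide serves twice and the ring needs only relative stereocontrol. Everything rests on the bond between ring carbon C2 and its aryl carbon: C2 is benzylic and bonded to O1, hence a latent oxocarbenium carbon. In the key step the arylzinc from that bromide displaces the sulfinate of a 2-benzenesulfonyl-5-aryl-3,4-cis-dimethyloxolane; the aryl group enters opposite the two cis methyl groups, joining the halves and setting the last ring stereocenter at once. The sulfone arises from meso-2,3-dimethylsuccinic anhydride and the same bromide.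

Key step: step 11

Abbreviations: TBS = tert-butyldimethylsilyl; Ar* = 4-{[(1R,2S)-1-(TBS-oxy)-1-(3,4-dimethoxyphenyl)propan-2-yl]oxy}-3-methoxyphenyl.

Remark on the chemistry: because the oxolane core is meso and both arms are identical, the diastereomer of 13–17 with the mirror-image core gives the same compound 20. The chiral ligand in step 7 (the antipode that delivers 13, its sense to be fixed on the first run) therefore only keeps 13–17 as essentially one diastereomer. Compounds 16 and 17 are anomer mixtures at C2; both anomers give the same cation in step 11.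

**Step 1**
Reactants: 1 4-bromo-2-methoxyphenol; 2 methyl (R)-lactate
Product: 3 methyl (2S)-2-(4-bromo-2-methoxyphenoxy)propanoate
Conditions: PPh3, DIAD, THF, 0 °C → rt
Reagents that add atoms: none
Why: Mitsunobu etherification: the phenol displaces the phosphonium-activated secondary hydroxyl in an SN2 reaction with inversion, so the (R) lactate should give the (S) aryl ether.

**Step 2**
Reactants: 3 methyl (2S)-2-(4-bromo-2-methoxyphenoxy)propanoate
Product: 4 (2S)-2-(4-bromo-2-methoxyphenoxy)-N-methoxy-N-methylpropanamide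
Conditions: MeNH(OMe)·HCl, i-PrMgCl, THF, −20 °C
Reagents that add atoms: N,O-dimethylhydroxylamine hydrochloride, CNOC.Cl
Why: Weinreb amide formation by aminolysis of the ester with the chloromagnesium amide of N,O-dimethylhydroxylamine, which is weakly basic at −20 °C and should leave the α-aryloxy stereocenter untouched.

**Step 3**
Reactants: 4 (2S)-2-(4-bromo-2-methoxyphenoxy)-N-methoxy-N-methylpropanamide; 5 3,4-dimethoxyphenylmagnesium bromide (THF solution)
Product: 6 (2S)-2-(4-bromo-2-methoxyphenoxy)-1-(3,4-dimethoxyphenyl)propan-1-one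
Conditions: THF, 0 °C; aq. NH4Cl
Reagents that add atoms: none
Why: Weinreb ketone synthesis: the magnesium-chelated tetrahedral adduct survives until quench, so one aryl group adds and the α-stereocenter is not enolised, and the aryl bromide does not exchange with an aryl Grignard reagent at 0 °C.

**Step 4**
Reactants: 6 (2S)-2-(4-bromo-2-methoxyphenoxy)-1-(3,4-dimethoxyphenyl)propan-1-one
Product: 7 (1R,2S)-2-(4-bromo-2-methoxyphenoxy)-1-(3,4-dimethoxyphenyl)propan-1-ol (erythro)
Conditions: Zn(BH4)2 (ethereal stock solution), Et2O, −30 → 0 °C; aq. NH4Cl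
Reagents that add atoms: none
Why: Chelation-controlled (Cram chelate) hydride reduction: zinc bridges the carbonyl oxygen and the α-aryloxy oxygen and hydride enters past hydrogen, away from the methyl group, which should set C1 as (R) and give the erythro (1R,2S) alcohol.

**Step 5**
Reactants: 7 (1R,2S)-2-(4-bromo-2-methoxyphenoxy)-1-(3,4-dimethoxyphenyl)propan-1-ol
Product: 8 arm bromide Ar*–Br, tert-butyl{[(1R,2S)-2-(4-bromo-2-methoxyphenoxy)-1-(3,4-dimethoxyphenyl)propyl]oxy}dimethylsilane
Conditions: TBSOTf, 2,6-lutidine, CH2Cl2, 0 °C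
Reagents that add atoms: tert-butyldimethylsilyl triflate, CC(C)(C)[Si](C)(C)OS(=O)(=O)C(F)(F)F
Why: Silyl ether formation with the silyl triflate, which is reactive enough for the hindered secondary benzylic alcohol; the TBS ether masks the only acidic proton before the organometallic steps.

**Step 6**
Reactants: 9 meso-2,3-dimethylsuccinic acid
Product: 10 cis-2,3-dimethylsuccinic anhydride, (3R,4S)-3,4-dimethyloxolane-2,5-dione
Conditions: AcCl (neat), 50 °C; evaporate
Reagents that add atoms: none
Why: Cyclodehydration of the 1,4-diacid with acetyl chloride gives the five-membered anhydride under non-basic conditions, so the meso (cis) relationship should be retained.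

**Step 7**
Reactants: 8 arm bromide Ar*–Br; 10 cis-2,3-dimethylsuccinic anhydride
Product: 13 (2S,3R)-4-Ar*-2,3-dimethyl-4-oxobutanoic acid, via aryllithium Ar*–Li 11 (not isolated), via arylzinc triflate Ar*–ZnOTf 12 (not isolated)
Conditions: n-BuLi, THF, −78 °C; Zn(OTf)2, −78 °C → rt; then 10 (1.5 equiv), [Rh(cod)Cl]2 (cat.), TADDOL-derived phosphoramidite ligand (cat.), DMF, 50 °C; aq. HCl
Reagents that add atoms: none
Why: Rhodium-catalysed acylation of an arylzinc by a cyclic anhydride (enantioselective desymmetrisation of a meso anhydride): bromine–lithium exchange and transmetalation to zinc are followed by aryl transfer to one of the two enantiotopic carbonyls under control of the chiral ligand, without epimerisation of the anti-dimethyl unit.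

**Step 8**
Reactants: 13 (2S,3R)-4-Ar*-2,3-dimethyl-4-oxobutanoic acid
Product: 15 (3S,4R,5R)-5-Ar*-3,4-dimethyloxolan-2-one (3,4-cis-4,5-trans lactone), via hydroxy acid 14 (not isolated)
Conditions: LiBH(s-Bu)3 (2.5 equiv), THF, −78 °C; aq. HCl to pH 3; PPTS (cat.), CH2Cl2, rt
Reagents that add atoms: none
Why: Felkin–Anh reduction of the aryl ketone with a bulky hydride: hydride adds anti to the CH(Me)CO2Li group and past hydrogen, which should set the carbinol carbon as (R), and acidification closes the γ-lactone with the aryl group trans to the C4 methyl.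

**Step 9**
Reactants: 15 (3S,4R,5R)-5-Ar*-3,4-dimethyloxolan-2-one
Product: 16 (3S,4R,5R)-5-Ar*-3,4-dimethyloxolan-2-ol (lactol, anomer mixture)
Conditions: i-Bu2AlH (1.1 equiv), CH2Cl2, −78 °C; aq. potassium sodium tartrate work-up
Reagents that add atoms: none
Why: Partial reduction of the lactone with i-Bu2AlH at −78 °C stops at the lactol because the tetrahedral aluminium alkoxide is stable until quench.

**Step 10**
Reactants: 16 (3S,4R,5R)-5-Ar*-3,4-dimethyloxolan-2-ol
Product: 17 (3S,4R,5R)-2-(benzenesulfonyl)-5-Ar*-3,4-dimethyloxolane (anomer mixture)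
Conditions: PhSO2H, CaCl2, CH2Cl2, rt
Reagents that add atoms: benzenesulfinic acid, O=S(O)c1ccccc1
Why: Acid-mediated exchange of the anomeric hydroxyl for sulfinate (lactol to 2-sulfonyl cyclic ether through the oxocarbenium ion, sulfur as the nucleophile), driven by uptake of water by CaCl2.

**Step 11**
Reactants: 8 arm bromide Ar*–Br (2.5 equiv); 17 (3S,4R,5R)-2-(benzenesulfonyl)-5-Ar*-3,4-dimethyloxolane
Product: 20 (2S,3S,4R,5R)-2,5-bis(Ar*)-3,4-dimethyloxolane (bis-TBS ether of the target), via arylmagnesium bromide Ar*–MgBr 18 (not isolated), via arylzinc bromide Ar*–ZnBr 19 (not isolated)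
Conditions: Mg turnings (I2 cat.), THF, 45 °C; ZnBr2 (1.1 equiv per Grignard reagent), 0 °C → rt; then 17, rt; aq. NH4Cl
Reagents that add atoms: none
Why: Ley-type substitution of a 2-benzenesulfonyl cyclic ether by an arylzinc: magnesium insertion into the C–Br bond of 8 and transmetalation with ZnBr2 give arylzinc bromide 19, the divalent zinc and magnesium bromides in the mixture ionise the C2–S bond of 17 to the O1=C2 oxocarbenium ion, and the aryl group of 19 is transferred to C2, forming the aryl–C2 bond. The closest known reaction type is the displacement of anomeric sulfones by organozinc reagents made from Grignard reagents and ZnBr2, used for C-glycosides and other 2-substituted cyclic ethers. No ring is closed, since the oxolane is preformed. The new stereocenter C2 (S) is set by the substrate: in the envelope with C4 as the flap, C4-methyl and C5-aryl pseudoequatorial and C3-methyl pseudoaxial, inside attack comes from the face opposite both cis methyl groups, which should give the 2,3-trans-3,4-cis-4,5-trans ring. The step needs this facial selectivity, no loss of the cis C3/C4 relationship through the enol ether, and survival of the two benzylic silyl ethers and the C5 benzylic ether; the ethereal solvent, the ambient temperature and the mild Lewis acidity of the zinc and magnesium bromides should secure this, and both anomers of 17 funnel into the same cation.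

**Step 12**
Reactants: 20 (2S,3S,4R,5R)-2,5-bis(Ar*)-3,4-dimethyloxolane
Product: 21 target, (1R,2S)-1-(3,4-dimethoxyphenyl)-2-[4-[(2S,3S,4R,5R)-5-[4-[(1R,2S)-1-(3,4-dimethoxyphenyl)-1-hydroxypropan-2-yl]oxy-3-methoxyphenyl]-3,4-dimethyloxolan-2-yl]-2-methoxyphenoxy]propan-1-ol
Conditions: Bu4NF, THF, rt → 40 °C
Reagents that add atoms: none
Why: Fluoride-mediated cleavage of both silyl ethers (Si–F bond formation) under non-acidic conditions that should leave the benzylic ether carbons of the ring and arms untouched.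

**Compound list**

1 | 4-bromo-2-methoxyphenol | Oc1ccc(Br)cc1OC | starting material
2 | methyl (R)-lactate | C[C@@H](O)C(=O)OC | starting material
3 | methyl (2S)-2-(4-bromo-2-methoxyphenoxy)propanoate | C[C@H](Oc1ccc(Br)cc1OC)C(=O)OC | intermediate
4 | (2S)-2-(4-bromo-2-methoxyphenoxy)-N-methoxy-N-methylpropanamide | C[C@H](Oc1ccc(Br)cc1OC)C(=O)N(C)OC | intermediate
5 | 3,4-dimethoxyphenylmagnesium bromide | COc1ccc([Mg]Br)cc1OC | starting material
6 | (2S)-2-(4-bromo-2-methoxyphenoxy)-1-(3,4-dimethoxyphenyl)propan-1-one | C[C@H](Oc1ccc(Br)cc1OC)C(=O)c1ccc(OC)c(OC)c1 | intermediate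
7 | (1R,2S)-2-(4-bromo-2-methoxyphenoxy)-1-(3,4-dimethoxyphenyl)propan-1-ol | C[C@H](Oc1ccc(Br)cc1OC)[C@H](O)c1ccc(OC)c(OC)c1 | intermediate
8 | arm bromide Ar*–Br, TBS ether of 7 | C[C@H](Oc1ccc(Br)cc1OC)[C@H](O[Si](C)(C)C(C)(C)C)c1ccc(OC)c(OC)c1 | intermediate
9 | meso-2,3-dimethylsuccinic acid | C[C@@H](C(=O)O)[C@H](C)C(=O)O | starting material
10 | cis-2,3-dimethylsuccinic anhydride | C[C@@H]1[C@H](C)C(=O)OC1=O | intermediate
11 | aryllithium Ar*–Li (not isolated) | [Li]c1ccc(O[C@@H](C)[C@H](O[Si](C)(C)C(C)(C)C)c2ccc(OC)c(OC)c2)c(OC)c1 | intermediate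
12 | arylzinc triflate Ar*–ZnOTf (not isolated) | FC(F)(F)S(=O)(=O)O[Zn]c1ccc(O[C@@H](C)[C@H](O[Si](C)(C)C(C)(C)C)c2ccc(OC)c(OC)c2)c(OC)c1 | intermediate
13 | (2S,3R)-4-Ar*-2,3-dimethyl-4-oxobutanoic acid | OC(=O)[C@@H](C)[C@@H](C)C(=O)c1ccc(O[C@@H](C)[C@H](O[Si](C)(C)C(C)(C)C)c2ccc(OC)c(OC)c2)c(OC)c1 | intermediate
14 | (2S,3R,4R)-4-Ar*-4-hydroxy-2,3-dimethylbutanoic acid (not isolated) | OC(=O)[C@@H](C)[C@@H](C)[C@@H](O)c1ccc(O[C@@H](C)[C@H](O[Si](C)(C)C(C)(C)C)c2ccc(OC)c(OC)c2)c(OC)c1 | intermediate
15 | (3S,4R,5R)-5-Ar*-3,4-dimethyloxolan-2-one | O=C1O[C@@H](c2ccc(O[C@@H](C)[C@H](O[Si](C)(C)C(C)(C)C)c3ccc(OC)c(OC)c3)c(OC)c2)[C@H](C)[C@@H]1C | intermediate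
16 | (3S,4R,5R)-5-Ar*-3,4-dimethyloxolan-2-ol, anomer mixture | OC1O[C@@H](c2ccc(O[C@@H](C)[C@H](O[Si](C)(C)C(C)(C)C)c3ccc(OC)c(OC)c3)c(OC)c2)[C@H](C)[C@@H]1C | intermediate
17 | (3S,4R,5R)-2-(benzenesulfonyl)-5-Ar*-3,4-dimethyloxolane, anomer mixture | O=S(=O)(c1ccccc1)C1O[C@@H](c2ccc(O[C@@H](C)[C@H](O[Si](C)(C)C(C)(C)C)c3ccc(OC)c(OC)c3)c(OC)c2)[C@H](C)[C@@H]1C | intermediate
18 | arylmagnesium bromide Ar*–MgBr (not isolated) | Br[Mg]c1ccc(O[C@@H](C)[C@H](O[Si](C)(C)C(C)(C)C)c2ccc(OC)c(OC)c2)c(OC)c1 | intermediate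
19 | arylzinc bromide Ar*–ZnBr (not isolated) | Br[Zn]c1ccc(O[C@@H](C)[C@H](O[Si](C)(C)C(C)(C)C)c2ccc(OC)c(OC)c2)c(OC)c1 | intermediate
20 | (2S,3S,4R,5R)-2,5-bis(Ar*)-3,4-dimethyloxolane | COc1ccc([C@@H](O[Si](C)(C)C(C)(C)C)[C@H](C)Oc2ccc([C@H]3O[C@@H](c4ccc(O[C@@H](C)[C@H](O[Si](C)(C)C(C)(C)C)c5ccc(OC)c(OC)c5)c(OC)c4)[C@H](C)[C@@H]3C)cc2OC)cc1OC | intermediate
21 | target CNP0116650.10 | COc1ccc([C@@H](O)[C@H](C)Oc2ccc([C@H]3O[C@@H](c4ccc(O[C@@H](C)[C@H](O)c5ccc(OC)c(OC)c5)c(OC)c4)[C@H](C)[C@@H]3C)cc2OC)cc1OC | target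

**Count.** Total steps: 12. Longest linear sequence: 11 (steps 1–5, then 7–12; step 6 is a one-step side branch).

**Steps most likely to fail**

Step 11 (key step). The aryl group may enter on the wrong face of the oxocarbenium ion, the cation may lose the C3 proton to the enol ether and scramble the cis-dimethyl unit, or ionisation of the sulfone may be sluggish with the bulky arylzinc. The fallback sets out from lactol 16 and separates C–C bond formation from stereocontrol. Excess arylmagnesium bromide 18 (made from 8 as in step 11, 3 equiv) is added in THF at 0 °C → rt; the first equivalent deprotonates the lactol and the next opens it through its hydroxy aldehyde form to the (2S,3R,4R)-1,4-bis(Ar*)-2,3-dimethylbutane-1,4-diol F1, formed as a mixture at the new carbinol carbon. Acid-catalysed cyclodehydration (camphorsulfonic acid cat., CH2Cl2, 0 °C) then proceeds through the p-alkoxybenzylic cation. Ring closure is reversible at both benzylic carbons and should converge on the ring with each aryl group trans to its neighbouring methyl. The fallback comes back to the route at 20.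

Step 7. Aryl transfer from the hindered, electron-rich arylzinc to rhodium may be slow, so that protonation or homocoupling of the arylzinc competes, or the anti-dimethyl unit may epimerise. The fallback sets out from anhydride 10. Methanolysis catalysed by a modified cinchona alkaloid ((DHQ)2AQN or (DHQD)2AQN, whichever pseudo-enantiomer delivers F2; Et2O, −20 °C) should give the half-ester (2R,3S)-4-methoxy-2,3-dimethyl-4-oxobutanoic acid F2. Oxalyl chloride with catalytic DMF converts it into methyl (2S,3R)-4-chloro-2,3-dimethyl-4-oxobutanoate F3. Acylation of arylzinc bromide 19 (made from 8 as in step 11) with Pd(PPh3)4 as the zerovalent palladium catalyst in THF at 0 °C gives methyl (2S,3R)-4-Ar*-2,3-dimethyl-4-oxobutanoate F4. Reduction with LiBH(s-Bu)3 at −78 °C gives the alkoxide of methyl (2S,3R,4R)-4-Ar*-4-hydroxy-2,3-dimethylbutanoate F5, which lactonises on warming. The fallback comes back to the route at 15.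

Step 8. Hydride delivery may show poor facial selectivity, or prefer the face that leads to the 4,5-cis lactone. The fallback sets out from 13 and corrects the carbinol carbon by inversion instead of by reagent choice. The ketone is reduced without regard to selectivity (NaBH4, MeOH, 0 °C, then acid) and the lactones are separated. The all-cis lactone (3S,4R,5S)-5-Ar*-3,4-dimethyloxolan-2-one F6 is opened with LiOH in THF/H2O to (2S,3R,4S)-4-Ar*-4-hydroxy-2,3-dimethylbutanoic acid F7. Mitsunobu lactonisation (PPh3, DIAD, THF, 0 °C) closes the ring with inversion at the benzylic carbinol carbon. The fallback comes back to the route at 15.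

**Further compounds**

F1 | step 11 | (2S,3R,4R)-1,4-bis(Ar*)-2,3-dimethylbutane-1,4-diol, epimer mixture at C1 | OC(c1ccc(O[C@@H](C)[C@H](O[Si](C)(C)C(C)(C)C)c2ccc(OC)c(OC)c2)c(OC)c1)[C@@H](C)[C@@H](C)[C@@H](O)c1ccc(O[C@@H](C)[C@H](O[Si](C)(C)C(C)(C)C)c2ccc(OC)c(OC)c2)c(OC)c1
F2 | step 7 | (2R,3S)-4-methoxy-2,3-dimethyl-4-oxobutanoic acid | COC(=O)[C@@H](C)[C@@H](C)C(=O)O
F3 | step 7 | methyl (2S,3R)-4-chloro-2,3-dimethyl-4-oxobutanoate | COC(=O)[C@@H](C)[C@@H](C)C(=O)Cl
F4 | step 7 | methyl (2S,3R)-4-Ar*-2,3-dimethyl-4-oxobutanoate | COC(=O)[C@@H](C)[C@@H](C)C(=O)c1ccc(O[C@@H](C)[C@H](O[Si](C)(C)C(C)(C)C)c2ccc(OC)c(OC)c2)c(OC)c1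
F5 | step 7 | methyl (2S,3R,4R)-4-Ar*-4-hydroxy-2,3-dimethylbutanoate | COC(=O)[C@@H](C)[C@@H](C)[C@@H](O)c1ccc(O[C@@H](C)[C@H](O[Si](C)(C)C(C)(C)C)c2ccc(OC)c(OC)c2)c(OC)c1
F6 | step 8 | (3S,4R,5S)-5-Ar*-3,4-dimethyloxolan-2-one | O=C1O[C@H](c2ccc(O[C@@H](C)[C@H](O[Si](C)(C)C(C)(C)C)c3ccc(OC)c(OC)c3)c(OC)c2)[C@H](C)[C@@H]1C
F7 | step 8 | (2S,3R,4S)-4-Ar*-4-hydroxy-2,3-dimethylbutanoic acid | OC(=O)[C@@H](C)[C@@H](C)[C@H](O)c1ccc(O[C@@H](C)[C@H](O[Si](C)(C)C(C)(C)C)c2ccc(OC)c(OC)c2)c(OC)c1
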